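## Structural features

The target is a hexasubstituted benzene (phloroglucinol core, ring A) fused to a 2,3-dimethylchroman-4-one (ring B: O1, C2, C3, C4, C4a, C8a). It carries a prenyl group at C6 between the C5 and C7 phenols, and at C8 an (R)-configured chain C1'H(propyl)–C2'H2–C3'O2Me. C2 (R) and C3 (S) are adjacent and cis. C3 is alpha to the C4 ketone and ring B can open by retro-oxa-Michael reaction, so the cis pair is the kinetic arrangement and must be made late and kept away from base. C1' is isolated from this pair (1,5 to C2 across O1–C8a–C8) and cannot be relayed from it; it sits on a benzylic carbon whose ring carbon C8 is flanked by two oxygens. The atoms O1, C8a, C8, C1', C2', C3' form a latent 2-oxygenated chroman (a ring-opened dihydrocoumarin). The key step exploits this 1,5-relationship between the ring B oxygen O1 and the carboxyl carbon C3' through an ortho-quinone methide at C8a/C8/C1'. Fragile groups are the prenyl alkene (no hydrogenation or ozone; acid can cyclise it onto a flanking phenol), the cis-chromanone, and the hydroxy ester, which can relactonise. The real difficulty is twofold: three different carbon substituents and three differentiated oxygens must be placed on alternate ring carbons, and the absolute configuration at C1' must be set on a di-ortho-oxygenated benzylic carbon.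

## Logic of the disconnections

**O1–C2 bond (24 to 23 to 22).** After removal of the two MOM groups from the C5 and C7 oxygens, ring B is opened at O1–C2. The forward step is an intramolecular SN2 closure with inversion at the carbinol carbon. This turns the kinetic cis pair C2/C3 into an acyclic anti hydroxy ketone whose two centres can be bought. The demand is that only the C8a phenol is free when the ring closes (C5–O masked), that the closure does not pass through the enone, and that it comes late.

**C3'–OMe and O1–H (22 to 21 to 20 to 19 to 18).** The methyl ester and the free C8a phenol are traced to a lactone O1–C3', then to the lactol, then to the mixed acetal 18. The acetal ties O1 and the carboxyl carbon into one ring that is inert to organolithium reagents. The unveiling must spare the silyl ether, the MOM ethers and the prenyl group.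

**C4–C4a bond (18 to 16 plus 5; 5 to 4 to 3 to 1).** The acyl group is attached at the last free ring position by directed metalation and acylation with amide 5. The anti stereodiad of 5 comes from 1 by alkylation of its dianion (the C–CH3 bond). The forward steps must keep the centre alpha to the carbonyl.

**C6–prenyl bond (16 to 14).** The prenyl group is introduced by metalation between the two MOM ethers. This requires metalation at C6 rather than C8 of the chromane 14.

**C1'–C2' and O1–C(acetal) bonds, key disconnection (14 to 13 plus 7; 13 to 10).** The chroman acetal is cut across the pyran ring into the ortho-quinone methide 13 and the chiral vinyl ether 7. 13 arises from 10 by addition of a propyl Grignard reagent, which also forms the C1'–propyl bond. One operation therefore assembles the benzylic centre from three components, closes the oxygen ring on the oxygen that will become O1, and masks the carboxyl carbon. The product, with two stereocentres on a tetrasubstituted arene, goes back to an achiral aldehyde. In one sentence: a Grignard-triggered ortho-quinone methide from the O-Boc salicylaldehyde 10 is caught by the chiral vinyl ether 7 in a hetero-Diels–Alder reaction. The step must deliver the E-configured 13, endo approach and facial control by the auxiliary.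

**Protecting-group pattern (10 to 9 to 8; 7 to 6).** The one hydroxyl of 8 that stays free in 9 (the chelated one) becomes the carbonate of 10, then the pyran oxygen of 14, then O1 of ring B. This single choice fixes the whole substitution pattern: the oxygen para to the formyl carbon is the one that must stay masked during ring B closure.

## Other disconnections considered

**Alternative 1:** (the first to come to mind) Cut the aryl C8–C1' bond and the C4–C4a and O1–C2 bonds on the free phloroglucinol nucleus. Forward: Pechmann condensation of phloroglucinol with ethyl 3-oxohexanoate to coumarin A1, Friedel–Crafts acylation with tigloyl chloride to A2, oxa-Michael closure to A3, C-prenylation, enantioselective conjugate reduction of the coumarin and methanolysis. Grounds for preferring the chosen plan: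
- Nothing in A1 directs the acyl group to C6 over C8, or the ring closure to the 5-oxygen over the 7-oxygen.
- The oxa-Michael closure sets C2/C3 under equilibrating conditions, so the trans isomer and a racemate are expected.
- C1' would have to be set by reagent control on a fully substituted coumarin, beside a prenyl group and a base-sensitive chromanone.

**Alternative 2:** Cut the three C–H bonds at C1', C2 and C3: all stereocentres come from hydride delivery and protonation on the flat coumarin–chromone A4. Forward: double asymmetric conjugate reduction with a chiral copper hydride to A5, then methanolysis. The step count is attractive. Grounds against: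
- The tetrasubstituted C2=C3 bond is a poor acceptor.
- C3 would arise by protonation of an enolate and not from the catalyst, and can drift to trans.
- One ligand would have to control two electronically different acceptors.
- A4 has the same unresolved annulation regiochemistry as alternative 1.

**Alternative 3:** Cut the C8–C1' bond and form it by a [3,3] shift from O1 (aromatic Claisen rearrangement with 1,3-chirality transfer). Forward: the symmetric phenol A6 is etherified with inversion by allylic alcohol A7 to A8, which rearranges on heating through a chair to A9 (either ortho carbon, equivalent). The propenyl group is then hydrogenated to propyl and the silyloxyethyl arm oxidised to the ester. This uses the same relay oxygen and has a geometry-defined transition state, which is a real advantage. Grounds against: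
- A7 needs about four steps of its own.
- The etherification can leak through SN2' substitution.
- Hydrogenation must precede prenylation, and the prenyl group can then no longer be introduced by directed metalation.
- Two extra oxidation steps are needed; the plan is estimated at six or more steps longer than the route through 14.

Key step: step 7

Assumption: the (1S,2R) enantiomer of the auxiliary is assigned from the model in which the s-trans vinyl ether is attacked on the face remote from the phenyl group; should the sense be the opposite, the (1R,2S) enantiomer would be used and every later step stays the same.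

## Steps

Step 1
Reactants: 1 ethyl (S)-3-hydroxybutanoate
Product: 3 ethyl (2S,3S)-3-hydroxy-2-methylbutanoate, via dilithium alkoxide enolate 2 (not isolated)
Conditions: LiN(iPr)2 (2.2 equiv), THF, −50 → −20 °C; MeI, DMPU, −78 → 0 °C; aq. NH4Cl
Reagents that add atoms: iodomethane CI
Why: Fráter–Seebach alkylation; the chelated dianion 2 should be methylated on the face opposite to the C3 methyl group, giving mainly the 2,3-anti (2S,3S) ester with C3 untouched.

Step 2
Reactants: 3 ethyl (2S,3S)-3-hydroxy-2-methylbutanoate
Product: 4 ethyl (2S,3S)-3-[(tert-butyldimethylsilyl)oxy]-2-methylbutanoate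
Conditions: TBSCl, imidazole, DMF, rt
Reagents that add atoms: tert-butyldimethylsilyl chloride CC(C)(C)[Si](C)(C)Cl
Why: Standard silylation of a secondary alcohol; the ether blocks the hydroxyl during the aryllithium acylation and the lactol oxidation.

Step 3
Reactants: 4 ethyl (2S,3S)-3-[(tert-butyldimethylsilyl)oxy]-2-methylbutanoate
Product: 5 (2S,3S)-3-[(tert-butyldimethylsilyl)oxy]-N-methoxy-N,2-dimethylbutanamide
Conditions: MeNHOMe·HCl, iPrMgCl, THF, −20 → 0 °C
Reagents that add atoms: N,O-dimethylhydroxylamine hydrochloride CNOC.Cl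
Why: Ester to Weinreb amide through the magnesium amide; acyl substitution should outrun enolisation at this temperature, so the alpha centre is kept.

Step 4
Reactants: 6 (1S,2R)-2-phenylcyclohexan-1-ol
Product: 7 (1S,2R)-2-phenylcyclohexyl vinyl ether
Conditions: butyl vinyl ether (solvent), Pd(OCOCF3)2 (cat.), 4,7-diphenyl-1,10-phenanthroline (cat.), Et3N (cat.), 75 °C
Reagents that add atoms: butyl vinyl ether C=COCCCC
Why: Palladium-catalysed transfer vinylation of a secondary alcohol; no stereocentre is touched.

Step 5
Reactants: 8 2,4,6-trihydroxybenzaldehyde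
Product: 9 2-hydroxy-4,6-bis(methoxymethoxy)benzaldehyde
Conditions: MOMCl (2.1 equiv), iPr2NEt, CH2Cl2, 0 °C → rt
Reagents that add atoms: chloromethyl methyl ether COCCl
Why: Selective alkylation of phenols; the hydroxyl that is hydrogen-bonded to the formyl group is the least nucleophilic and should stay free.

Step 6
Reactants: 9 2-hydroxy-4,6-bis(methoxymethoxy)benzaldehyde
Product: 10 tert-butyl 2-formyl-3,5-bis(methoxymethoxy)phenyl carbonate
Conditions: Boc2O, DMAP (cat.), CH2Cl2, rt
Reagents that add atoms: di-tert-butyl dicarbonate CC(C)(C)OC(=O)OC(=O)OC(C)(C)C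
Why: DMAP-catalysed carbonate formation on the single free phenol; this marks the oxygen that will leave as the ortho-quinone methide oxygen.

Step 7
Reactants: 10 tert-butyl 2-formyl-3,5-bis(methoxymethoxy)phenyl carbonate; 7 (1S,2R)-2-phenylcyclohexyl vinyl ether
Product: 14 (2R,4R)-5,7-bis(methoxymethoxy)-2-{[(1S,2R)-2-phenylcyclohexyl]oxy}-4-propylchromane, via bromomagnesium benzylic alkoxide 11 (not isolated), via benzylic tert-butyl carbonate 12 (not isolated), via ortho-quinone methide 13 (not isolated)
Conditions: 7 (2.5 equiv), nPrMgBr (1.05 equiv), Et2O, −78 °C → rt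
Reagents that add atoms: n-propylmagnesium bromide CCC[Mg]Br
Why: The Grignard reagent adds to the aldehyde of 10 faster than to the carbonate; alkoxide 11 takes over the Boc group through a six-membered transition state to give 12, whose magnesium phenoxide expels tert-butyl carbonate below room temperature to give 13, which is trapped before it can dimerise or tautomerise to the vinylphenol. The closest known reaction type is the three-component ortho-quinone methide reaction of O-Boc salicylaldehydes, with inverse-demand hetero-Diels–Alder trapping by vinyl ethers of trans-2-phenylcyclohexanol. The dihydropyran ring closes in a [4+2] mode (oxadiene O=C8a–C8=C1' plus the two carbons of the enol ether); the nucleophilic CH2 terminus bonds to C1' and the oxygen-bearing carbon to the quinone methide oxygen, so polarity fixes the regiochemistry. The acetal centre C2 is controlled by the auxiliary: the phenyl group covers one face of the s-trans vinyl ether, the diene adds to the Re face of the oxygen-bearing carbon, and C2 becomes R. C4 (the future C1') is controlled relative to C2 by the endo orientation of the alkoxy group and the E geometry of 13, which together give the 2,4-cis chromane and hence 4R. The step needs E over Z geometry in 13 and endo over exo approach; the Z isomer has its propyl group on the inside of the heterodiene where it hinders the dienophile, so cycloaddition should drain the E isomer, and the alkoxy-endo preference is general for this class. Site selectivity needs no control, because 10 has one carbonate only, and that oxygen becomes the pyran oxygen and later O1 of ring B.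

Step 8
Reactants: 14 (2R,4R)-5,7-bis(methoxymethoxy)-2-{[(1S,2R)-2-phenylcyclohexyl]oxy}-4-propylchromane
Product: 16 (2R,4R)-5,7-bis(methoxymethoxy)-6-(3-methylbut-2-en-1-yl)-2-{[(1S,2R)-2-phenylcyclohexyl]oxy}-4-propylchromane, via 6-lithiochromane 15 (not isolated)
Conditions: nBuLi, THF, 0 °C; prenyl bromide, −78 °C → rt
Reagents that add atoms: 1-bromo-3-methylbut-2-ene CC(C)=CCBr
Why: Directed ortho-metalation; C6–H lies between two chelating MOM ethers and should be removed in preference to C8–H, which has one MOM ether and the weakly directing acetal oxygen as neighbours. The aryllithium 15 is then alkylated at the primary carbon of prenyl bromide.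

Step 9
Reactants: 16 (2R,4R)-5,7-bis(methoxymethoxy)-6-(3-methylbut-2-en-1-yl)-2-{[(1S,2R)-2-phenylcyclohexyl]oxy}-4-propylchromane; 5 (2S,3S)-3-[(tert-butyldimethylsilyl)oxy]-N-methoxy-N,2-dimethylbutanamide
Product: 18 (2S,3S)-1-[(2R,4R)-5,7-bis(methoxymethoxy)-6-(3-methylbut-2-en-1-yl)-2-{[(1S,2R)-2-phenylcyclohexyl]oxy}-4-propylchroman-8-yl]-3-[(tert-butyldimethylsilyl)oxy]-2-methylbutan-1-one, via 8-lithiochromane 17 (not isolated)
Conditions: sBuLi, TMEDA, THF, −78 °C; 5, −78 → 0 °C; aq. NH4Cl
Reagents that add atoms: none
Why: Second directed ortho-metalation at the only ring C–H left (between a MOM ether and the pyran oxygen), then Weinreb ketone synthesis. The chelated tetrahedral adduct prevents over-addition and releases the ketone only on work-up, so the alpha centre is not exposed to base.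

Step 10
Reactants: 18 (2S,3S)-1-[(2R,4R)-5,7-bis(methoxymethoxy)-6-(3-methylbut-2-en-1-yl)-2-{[(1S,2R)-2-phenylcyclohexyl]oxy}-4-propylchroman-8-yl]-3-[(tert-butyldimethylsilyl)oxy]-2-methylbutan-1-one
Product: 19 (2S,3S)-3-[(tert-butyldimethylsilyl)oxy]-1-[(4R)-2-hydroxy-5,7-bis(methoxymethoxy)-6-(3-methylbut-2-en-1-yl)-4-propylchroman-8-yl]-2-methylbutan-1-one
Conditions: PPTS, acetone/H2O (5:1), 50 °C
Reagents that add atoms: water O
Why: Hydrolysis of a mixed aryl alkyl acetal under conditions expected to spare aryl MOM ethers and a secondary TBS ether; the auxiliary 6 is released for reuse and the C2 centre is no longer needed.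

Step 11
Reactants: 19 (2S,3S)-3-[(tert-butyldimethylsilyl)oxy]-1-[(4R)-2-hydroxy-5,7-bis(methoxymethoxy)-6-(3-methylbut-2-en-1-yl)-4-propylchroman-8-yl]-2-methylbutan-1-one
Product: 21 methyl (3R)-3-[3-[(2S,3S)-3-[(tert-butyldimethylsilyl)oxy]-2-methylbutanoyl]-2-hydroxy-4,6-bis(methoxymethoxy)-5-(3-methylbut-2-en-1-yl)phenyl]hexanoate, via dihydrocoumarin lactone 20 (not isolated)
Conditions: Ag2CO3 on Celite, toluene, 80 °C; filtration; then MeOH, K2CO3 (0.2 equiv), 0 °C; pH 7 buffer
Reagents that add atoms: methanol CO
Why: Lactol-to-lactone oxidation with Ag2CO3 on Celite is selective for hemiacetals and leaves the prenyl group, ketone and silyl ether alone. The aryl lactone 20 is then opened by methanol with catalytic carbonate; the released phenol is held in the open form by its hydrogen bond to the ketone.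

Step 12
Reactants: 21 methyl (3R)-3-[3-[(2S,3S)-3-[(tert-butyldimethylsilyl)oxy]-2-methylbutanoyl]-2-hydroxy-4,6-bis(methoxymethoxy)-5-(3-methylbut-2-en-1-yl)phenyl]hexanoate
Product: 22 methyl (3R)-3-[2-hydroxy-3-[(2S,3S)-3-hydroxy-2-methylbutanoyl]-4,6-bis(methoxymethoxy)-5-(3-methylbut-2-en-1-yl)phenyl]hexanoate
Conditions: HF·pyridine, pyridine/THF, 0 °C → rt
Reagents that add atoms: none
Why: Fluoride desilylation under buffered, non-basic conditions; these should not trigger retro-aldol or beta-elimination of the hydroxy ketone and leave the MOM ethers in place.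

Step 13
Reactants: 22 methyl (3R)-3-[2-hydroxy-3-[(2S,3S)-3-hydroxy-2-methylbutanoyl]-4,6-bis(methoxymethoxy)-5-(3-methylbut-2-en-1-yl)phenyl]hexanoate
Product: 23 methyl (3R)-3-[(2R,3S)-5,7-bis(methoxymethoxy)-2,3-dimethyl-6-(3-methylbut-2-en-1-yl)-4-oxochroman-8-yl]hexanoate
Conditions: PPh3, DIAD, toluene, 0 °C → rt
Reagents that add atoms: none
Why: Intramolecular Mitsunobu etherification (6-exo-tet) by the only free phenol, a type known for aldol-derived hydroxy ketones of acylphloroglucinols. SN2 inversion turns the (S)-carbinol into (R)-C2 while C3 is untouched, so the anti hydroxy ketone gives the cis (2R,3S) chromanone; the C5 oxygen is masked, so ring B can close only on O1.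

Step 14
Reactants: 23 methyl (3R)-3-[(2R,3S)-5,7-bis(methoxymethoxy)-2,3-dimethyl-6-(3-methylbut-2-en-1-yl)-4-oxochroman-8-yl]hexanoate
Product: 24 methyl (3R)-3-[(2R,3S)-5,7-dihydroxy-2,3-dimethyl-6-(3-methylbut-2-en-1-yl)-4-oxochroman-8-yl]hexanoate
Conditions: 3 M aq. HCl/MeOH (1:10), 40 °C; NaHCO3 before concentration
Reagents that add atoms: none
Why: Acidic cleavage of aryl MOM ethers, a standard last step for prenylated phenols. Methanol as solvent keeps the ester as the methyl ester and disfavours relactonisation; dilute acid at this temperature should neither cyclise the prenyl group onto a phenol nor epimerise C3.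

## Compound list

1 | ethyl (S)-3-hydroxybutanoate | C[C@H](O)CC(=O)OCC | starting material
2 | dilithium alkoxide enolate of 1 | C[C@H](O[Li])C=C(O[Li])OCC | intermediate
3 | ethyl (2S,3S)-3-hydroxy-2-methylbutanoate | C[C@H](O)[C@H](C)C(=O)OCC | intermediate
4 | ethyl (2S,3S)-3-[(tert-butyldimethylsilyl)oxy]-2-methylbutanoate | C[C@H](O[Si](C)(C)C(C)(C)C)[C@H](C)C(=O)OCC | intermediate
5 | (2S,3S)-3-[(tert-butyldimethylsilyl)oxy]-N-methoxy-N,2-dimethylbutanamide | C[C@H](O[Si](C)(C)C(C)(C)C)[C@H](C)C(=O)N(C)OC | intermediate
6 | (1S,2R)-2-phenylcyclohexan-1-ol (trans) | O[C@H]1CCCC[C@@H]1c1ccccc1 | starting material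
7 | (1S,2R)-2-phenylcyclohexyl vinyl ether | C=CO[C@H]1CCCC[C@@H]1c1ccccc1 | intermediate
8 | 2,4,6-trihydroxybenzaldehyde | O=Cc1c(O)cc(O)cc1O | starting material
9 | 2-hydroxy-4,6-bis(methoxymethoxy)benzaldehyde | O=Cc1c(O)cc(OCOC)cc1OCOC | intermediate
10 | tert-butyl 2-formyl-3,5-bis(methoxymethoxy)phenyl carbonate | O=Cc1c(OC(=O)OC(C)(C)C)cc(OCOC)cc1OCOC | intermediate
11 | tert-butyl 2-(1-hydroxybutyl)-3,5-bis(methoxymethoxy)phenyl carbonate, present as its bromomagnesium alkoxide (drawn neutral, racemic) | CCCC(O)c1c(OC(=O)OC(C)(C)C)cc(OCOC)cc1OCOC | intermediate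
12 | tert-butyl 1-[2-hydroxy-4,6-bis(methoxymethoxy)phenyl]butyl carbonate, present as its magnesium phenoxide (drawn neutral, racemic) | CCCC(OC(=O)OC(C)(C)C)c1c(O)cc(OCOC)cc1OCOC | intermediate
13 | (6E)-6-butylidene-3,5-bis(methoxymethoxy)cyclohexa-2,4-dien-1-one | CCC/C=C1/C(=O)C=C(OCOC)C=C1OCOC | intermediate
14 | (2R,4R)-5,7-bis(methoxymethoxy)-2-{[(1S,2R)-2-phenylcyclohexyl]oxy}-4-propylchromane | CCC[C@@H]1C[C@H](O[C@H]2CCCC[C@@H]2c2ccccc2)Oc2cc(OCOC)cc(OCOC)c21 | intermediate
15 | 6-lithio derivative of 14 | CCC[C@@H]1C[C@H](O[C@H]2CCCC[C@@H]2c2ccccc2)Oc2cc(OCOC)c([Li])c(OCOC)c21 | intermediate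
16 | (2R,4R)-5,7-bis(methoxymethoxy)-6-(3-methylbut-2-en-1-yl)-2-{[(1S,2R)-2-phenylcyclohexyl]oxy}-4-propylchromane | CCC[C@@H]1C[C@H](O[C@H]2CCCC[C@@H]2c2ccccc2)Oc2cc(OCOC)c(CC=C(C)C)c(OCOC)c21 | intermediate
17 | 8-lithio derivative of 16 | CCC[C@@H]1C[C@H](O[C@H]2CCCC[C@@H]2c2ccccc2)Oc2c([Li])c(OCOC)c(CC=C(C)C)c(OCOC)c21 | intermediate
18 | (2S,3S)-1-[(2R,4R)-5,7-bis(methoxymethoxy)-6-(3-methylbut-2-en-1-yl)-2-{[(1S,2R)-2-phenylcyclohexyl]oxy}-4-propylchroman-8-yl]-3-[(tert-butyldimethylsilyl)oxy]-2-methylbutan-1-one | CCC[C@@H]1C[C@H](O[C@H]2CCCC[C@@H]2c2ccccc2)Oc2c(C(=O)[C@@H](C)[C@H](C)O[Si](C)(C)C(C)(C)C)c(OCOC)c(CC=C(C)C)c(OCOC)c21 | intermediate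
19 | (2S,3S)-3-[(tert-butyldimethylsilyl)oxy]-1-[(4R)-2-hydroxy-5,7-bis(methoxymethoxy)-6-(3-methylbut-2-en-1-yl)-4-propylchroman-8-yl]-2-methylbutan-1-one (both C2 anomers) | CCC[C@@H]1CC(O)Oc2c(C(=O)[C@@H](C)[C@H](C)O[Si](C)(C)C(C)(C)C)c(OCOC)c(CC=C(C)C)c(OCOC)c21 | intermediate
20 | (4R)-8-[(2S,3S)-3-[(tert-butyldimethylsilyl)oxy]-2-methylbutanoyl]-5,7-bis(methoxymethoxy)-6-(3-methylbut-2-en-1-yl)-4-propylchroman-2-one | CCC[C@@H]1CC(=O)Oc2c(C(=O)[C@@H](C)[C@H](C)O[Si](C)(C)C(C)(C)C)c(OCOC)c(CC=C(C)C)c(OCOC)c21 | intermediate
21 | methyl (3R)-3-[3-[(2S,3S)-3-[(tert-butyldimethylsilyl)oxy]-2-methylbutanoyl]-2-hydroxy-4,6-bis(methoxymethoxy)-5-(3-methylbut-2-en-1-yl)phenyl]hexanoate | CCC[C@H](CC(=O)OC)c1c(O)c(C(=O)[C@@H](C)[C@H](C)O[Si](C)(C)C(C)(C)C)c(OCOC)c(CC=C(C)C)c1OCOC | intermediate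
22 | methyl (3R)-3-[2-hydroxy-3-[(2S,3S)-3-hydroxy-2-methylbutanoyl]-4,6-bis(methoxymethoxy)-5-(3-methylbut-2-en-1-yl)phenyl]hexanoate | CCC[C@H](CC(=O)OC)c1c(O)c(C(=O)[C@@H](C)[C@H](C)O)c(OCOC)c(CC=C(C)C)c1OCOC | intermediate
23 | methyl (3R)-3-[(2R,3S)-5,7-bis(methoxymethoxy)-2,3-dimethyl-6-(3-methylbut-2-en-1-yl)-4-oxochroman-8-yl]hexanoate | CCC[C@H](CC(=O)OC)c1c(OCOC)c(CC=C(C)C)c(OCOC)c2c1O[C@H](C)[C@H](C)C2=O | intermediate
24 | methyl (3R)-3-[(2R,3S)-5,7-dihydroxy-2,3-dimethyl-6-(3-methylbut-2-en-1-yl)-4-oxochroman-8-yl]hexanoate | CCC[C@H](CC(=O)OC)c1c(O)c(CC=C(C)C)c(O)c2c1O[C@H](C)[C@H](C)C2=O | target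

## Step count and least certain steps

Total step count: 14. Longest linear sequence: 10 steps (8 to 24, steps 5 to 14); steps 1 to 3 and step 4 are side branches.

**Step 7 (key step).** What may go wrong:
- Loss of configuration at C4 if the Z-configured quinone methide forms and cycloadds; in the E isomer the propyl group is in allylic strain with the neighbouring MOM ether.
- Tautomerisation of 13 to the vinylphenol before it is trapped.
- Facial induction opposite to the model.

Fallback, from 9 back to 14: annulation of 9 with (triphenylphosphoranylidene)ketene gives 5,7-bis(methoxymethoxy)-2H-chromen-2-one F1. Copper-catalysed enantioselective conjugate addition of nPrMgBr (CuBr·SMe2, Josiphos-type ferrocenyl diphosphine, tBuOMe, −78 °C) to this geometry-locked lactone gives (4R)-5,7-bis(methoxymethoxy)-4-propylchroman-2-one F2. Reduction with iBu2AlH at −78 °C gives (4R)-5,7-bis(methoxymethoxy)-4-propylchroman-2-ol F3. Acetalisation with 6 (PPTS, molecular sieves, CH2Cl2) gives 14, which is separated from its C2 epimer (2S,4R)-5,7-bis(methoxymethoxy)-2-{[(1S,2R)-2-phenylcyclohexyl]oxy}-4-propylchromane F4; F4 is recycled by re-equilibration under the same acid.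

**Step 9.** What may go wrong: lateral deprotonation at the benzylic and allylic CH2 of the prenyl group, which two MOM ethers also direct, in place of ring metalation at C8; deprotonation or N–O cleavage of the amide by the hindered aryllithium.

Fallback, from 16 back to 18: NBS (MeCN, −30 °C) brominates the only free ring position to give the 8-bromo derivative of 16 F5. tBuLi (2 equiv, −78 °C) effects bromine–lithium exchange to 17 without touching the prenyl CH2. 17 is added to (2S,3S)-3-[(tert-butyldimethylsilyl)oxy]-2-methylbutanal F6 (from 4 with iBu2AlH at −78 °C) to give the secondary benzylic alcohol corresponding to 18 F7, which Dess–Martin periodinane oxidises to 18.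

**Step 11.** What may go wrong: stalling of the heterogeneous oxidation if 19 rests as the ring-opened hydroxy aldehyde with its phenol chelated to the ketone; beta-elimination of silanolate during the basic methanolysis.

Fallback, from 19 back to 21: the open-chain aldehyde is oxidised with NaClO2, NaH2PO4 and 2-methylbut-2-ene in tBuOH/H2O to (3R)-3-[3-[(2S,3S)-3-[(tert-butyldimethylsilyl)oxy]-2-methylbutanoyl]-2-hydroxy-4,6-bis(methoxymethoxy)-5-(3-methylbut-2-en-1-yl)phenyl]hexanoic acid F8. TMSCHN2 (toluene/MeOH, 0 °C) then esterifies the carboxyl group in preference to the chelated phenol and gives 21.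

**Step 13.** What may go wrong: E1cB elimination of the activated hydroxyl to the 2-methylbut-2-enoyl ketone, then unselective oxa-Michael closure with loss of both ring B centres.

Fallback, from 22 back to 23: Dess–Martin oxidation gives the 1,3-diketone methyl (3R)-3-[2-hydroxy-4,6-bis(methoxymethoxy)-5-(3-methylbut-2-en-1-yl)-3-(2-methyl-3-oxobutanoyl)phenyl]hexanoate F9. Cyclodehydration (PPTS, toluene, 60 °C) gives the chromone methyl (3R)-3-[5,7-bis(methoxymethoxy)-2,3-dimethyl-6-(3-methylbut-2-en-1-yl)-4-oxo-4H-chromen-8-yl]hexanoate F10. Copper hydride conjugate reduction (Cu(OAc)2, the DTBM-SEGPHOS enantiomer that delivers hydride to the C2 face giving 2R, (EtO)2MeSiH) gives the silyl enol ether of 23 F11. Protonation with Bu4NF/AcOH at −78 °C on the face opposite to the C2 methyl group should give the cis ketone 23.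

## Further compounds

F1 | step 7 | 5,7-bis(methoxymethoxy)-2H-chromen-2-one | O=c1ccc2c(OCOC)cc(OCOC)cc2o1
F2 | step 7 | (4R)-5,7-bis(methoxymethoxy)-4-propylchroman-2-one | CCC[C@@H]1CC(=O)Oc2cc(OCOC)cc(OCOC)c21
F3 | step 7 | (4R)-5,7-bis(methoxymethoxy)-4-propylchroman-2-ol (both anomers) | CCC[C@@H]1CC(O)Oc2cc(OCOC)cc(OCOC)c21
F4 | step 7 | (2S,4R)-5,7-bis(methoxymethoxy)-2-{[(1S,2R)-2-phenylcyclohexyl]oxy}-4-propylchromane | CCC[C@@H]1C[C@@H](O[C@H]2CCCC[C@@H]2c2ccccc2)Oc2cc(OCOC)cc(OCOC)c21
F5 | step 9 | (2R,4R)-8-bromo-5,7-bis(methoxymethoxy)-6-(3-methylbut-2-en-1-yl)-2-{[(1S,2R)-2-phenylcyclohexyl]oxy}-4-propylchromane | CCC[C@@H]1C[C@H](O[C@H]2CCCC[C@@H]2c2ccccc2)Oc2c(Br)c(OCOC)c(CC=C(C)C)c(OCOC)c21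
F6 | step 9 | (2S,3S)-3-[(tert-butyldimethylsilyl)oxy]-2-methylbutanal | C[C@H](O[Si](C)(C)C(C)(C)C)[C@H](C)C=O
F7 | step 9 | secondary benzylic alcohol corresponding to ketone 18 (both carbinol epimers, other centres as in 18) | CCC[C@@H]1C[C@H](O[C@H]2CCCC[C@@H]2c2ccccc2)Oc2c(C(O)[C@@H](C)[C@H](C)O[Si](C)(C)C(C)(C)C)c(OCOC)c(CC=C(C)C)c(OCOC)c21
F8 | step 11 | (3R)-3-[3-[(2S,3S)-3-[(tert-butyldimethylsilyl)oxy]-2-methylbutanoyl]-2-hydroxy-4,6-bis(methoxymethoxy)-5-(3-methylbut-2-en-1-yl)phenyl]hexanoic acid | CCC[C@H](CC(=O)O)c1c(O)c(C(=O)[C@@H](C)[C@H](C)O[Si](C)(C)C(C)(C)C)c(OCOC)c(CC=C(C)C)c1OCOC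
F9 | step 13 | methyl (3R)-3-[2-hydroxy-4,6-bis(methoxymethoxy)-5-(3-methylbut-2-en-1-yl)-3-(2-methyl-3-oxobutanoyl)phenyl]hexanoate | CCC[C@H](CC(=O)OC)c1c(O)c(C(=O)C(C)C(C)=O)c(OCOC)c(CC=C(C)C)c1OCOC
F10 | step 13 | methyl (3R)-3-[5,7-bis(methoxymethoxy)-2,3-dimethyl-6-(3-methylbut-2-en-1-yl)-4-oxo-4H-chromen-8-yl]hexanoate | CCC[C@H](CC(=O)OC)c1c(OCOC)c(CC=C(C)C)c(OCOC)c2c1OC(C)=C(C)C2=O
F11 | step 13 | diethoxy(methyl)silyl enol ether of 23 (2R) | CCC[C@H](CC(=O)OC)c1c(OCOC)c(CC=C(C)C)c(OCOC)c2c1O[C@H](C)C(C)=C2O[Si](C)(OCC)OCC
A1 | alternative 1 | 5,7-dihydroxy-4-propyl-2H-chromen-2-one | CCCc1cc(=O)oc2cc(O)cc(O)c12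
A2 | alternative 1 | 5,7-dihydroxy-6-[(E)-2-methylbut-2-enoyl]-4-propyl-2H-chromen-2-one | CCCc1cc(=O)oc2cc(O)c(C(=O)/C(C)=C/C)c(O)c12
A3 | alternative 1 | coumarin-fused 2,3-dimethylchromanone closed on the coumarin 5-oxygen (racemic, stereoisomer mixture) | CCCc1cc(=O)oc2cc(O)c3C(=O)C(C)C(C)Oc3c12
A4 | alternative 2 | prenylated 4-propylcoumarin fused to a 5-hydroxy-2,3-dimethylchromone | CCCC1=CC(=O)Oc2c(CC=C(C)C)c(O)c3C(=O)C(C)=C(C)Oc3c12
A5 | alternative 2 | (4R)-dihydrocoumarin fused to the (2R,3S)-chromanone, the lactone form of 24 | CCC[C@@H]1CC(=O)Oc2c(CC=C(C)C)c(O)c3C(=O)[C@@H](C)[C@@H](C)Oc3c12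
A6 | alternative 3 | 3,5-bis(methoxymethoxy)phenol | COCOc1cc(O)cc(OCOC)c1
A7 | alternative 3 | (2S,3E)-6-[(tert-butyldimethylsilyl)oxy]hex-3-en-2-ol | C[C@H](O)/C=C/CCO[Si](C)(C)C(C)(C)C
A8 | alternative 3 | 1-{[(2R,3E)-6-[(tert-butyldimethylsilyl)oxy]hex-3-en-2-yl]oxy}-3,5-bis(methoxymethoxy)benzene | C[C@@H](Oc1cc(OCOC)cc(OCOC)c1)/C=C/CCO[Si](C)(C)C(C)(C)C
A9 | alternative 3 | 2-[(3S,4E)-1-[(tert-butyldimethylsilyl)oxy]hex-4-en-3-yl]-3,5-bis(methoxymethoxy)phenol | C/C=C/[C@H](CCO[Si](C)(C)C(C)(C)C)c1c(O)cc(OCOC)cc1OCOC
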